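**Retrosynthetic overview**

1. Target ⇐ 4α,6α-diol 10-tiglate 26 (two late acylations) ⇐ allylic diol 22 by α-face hydroboration of a C5=C6 double bond; 22 ⇐ 4α,5α-epoxy-6-ketone 20 by Wharton transposition; the 10α-OH of 20 ⇐ dienone 18 by 1,6-conjugate boration.
2. Key disconnection: epoxy dienone 18 ⇐ monocyclic α-chloro-1,6-diketone 16 by an intramolecular Darzens annulation. One operation forms the C4–C5 bond, the five-membered ring, the tertiary C4–O stereocentre and a temporary C5–O bond (oxirane) that is not in the target and is cleaved again in step 11.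
3. Enabling feature: the carbinol carbon C4 of the five-membered ring lies β to the oxygenated C6 of the seven-membered ring through the fusion carbon C5, so C4–C5 is an aldol bond of a C6 ketone. The other fusion atom C1 is quaternary and C7 is kept sp2, so C5 is the only enolisable position.
4. Seven-membered ring: [4+3] cycloaddition of 2,5-dimethylfuran (dearomatisation), bridge opening to prochiral 3,6-dimethylcyclohepta-2,6-dienone 7; C1 is then set by copper-catalysed asymmetric conjugate addition.
5. Ring order: seven-membered ring first (step 1, unveiled in step 3), cyclopentane last (step 9).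

Key step: step 9

Remark (numbering): C1 = quaternary fusion carbon (C15 methyl), C2, C3 = cyclopentane CH2, C4 = isopropyl carbinol, C5 = fusion CH, C6 = CH–O-aroyl, C7 = CH2, C8 = C(CH3)= (C14 methyl), C9 = CH=, C10 = CH–O-acyl; "daucane" is this skeleton; β = face of the C15 methyl, α = opposite face.
Remark (assumption): the SMILES is read as the (E)-2-methylbut-2-enoate (tiglate) with 4-OH cis to H5 and trans to the C15 methyl; compounds 1, 2, 8, 23 and 27 are taken as commercial.
Remark: the enantiomeric purity set in step 5 is to be raised, if needed, by recrystallisation of a crystalline later intermediate (22 or 26).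

**Step 1**
Reactants: 1 2,5-dimethylfuran; 2 1,1,3,3-tetrabromopropan-2-one
Product: 4 1,5-dimethyl-8-oxabicyclo[3.2.1]oct-6-en-3-one, via dibromo ketone 3 (not isolated)
Conditions: Zn–Ag couple, THF, −10 °C to rt; then Zn–Cu couple, NH4Cl, MeOH, rt
Reagents that add atoms: none
Why: [4+3] cycloaddition of the zinc oxyallyl cation from 2 with the furan diene, then reductive removal of both α-bromines, should give the meso oxabicyclic ketone, which has no stereochemical issue.

**Step 2**
Reactants: 4 1,5-dimethyl-8-oxabicyclo[3.2.1]oct-6-en-3-one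
Product: 5 1,5-dimethyl-8-oxabicyclo[3.2.1]octan-3-one
Conditions: H2 (1 atm), Pd/C, EtOAc, rt
Reagents that add atoms: none
Why: heterogeneous hydrogenation of the strained disubstituted double bond; ketone and ether bridge are inert and no stereocentre is created.

**Step 3**
Reactants: 5 1,5-dimethyl-8-oxabicyclo[3.2.1]octan-3-one
Product: 7 3,6-dimethylcyclohepta-2,6-dien-1-one, via silyloxy enone 6 (not isolated)
Conditions: TMSOTf, Et3N, CH2Cl2, 0 °C to rt; then p-TsOH·H2O (cat.), CH2Cl2, rt
Reagents that add atoms: none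
Why: enol silylation and TMSOTf-assisted β-elimination (E1cB-type retro-oxa-Michael) should open one bridgehead C–O bond, and acid then eliminates the tertiary β-silyloxy group to the cross-conjugated dienone; because 5 is meso, both modes of opening converge on achiral 7.

**Step 4**
Reactants: 8 4-methylpent-1-en-3-one
Product: 10 2-(2-bromoethyl)-2-(propan-2-yl)-1,3-dioxolane, via bromo ketone 9 (not isolated)
Conditions: HBr (g), CH2Cl2, 0 °C; then ethylene glycol, p-TsOH (cat.), benzene, reflux (Dean–Stark)
Reagents that add atoms: hydrogen bromide, Br; ethylene glycol, OCCO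
Why: conjugate hydrobromination of the vinyl ketone followed by acid-catalysed ketalisation, the standard route to β-bromo ketals.

**Step 5**
Reactants: 7 3,6-dimethylcyclohepta-2,6-dien-1-one; 10 2-(2-bromoethyl)-2-(propan-2-yl)-1,3-dioxolane
Product: 12 (6S)-3,6-dimethyl-6-{2-[2-(propan-2-yl)-1,3-dioxolan-2-yl]ethyl}cyclohept-2-en-1-one, via Grignard reagent 11 (not isolated)
Conditions: Mg, THF, 30 °C; then 7, Cu(OTf)2 (3 mol%), chiral N-mesityl-N′-(hydroxyalkyl)imidazolinium hexafluorophosphate (NHC precursor, 4 mol%), Et2O, 0 °C, slow addition; sat. aq. NH4Cl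
Reagents that add atoms: none
Why: copper-catalysed asymmetric conjugate addition of a Grignard reagent to a β-methyl cyclic enone should create the quaternary stereocentre C1; the two enone termini of 7 are homotopic, so the ligand (enantiomer chosen for the (S) product) alone fixes the configuration, and the magnesium dienolate formed cannot add a second time.

**Step 6**
Reactants: 12 (6S)-3,6-dimethyl-6-{2-[2-(propan-2-yl)-1,3-dioxolan-2-yl]ethyl}cyclohept-2-en-1-one
Product: 13 (6S)-3,6-dimethyl-6-{2-[2-(propan-2-yl)-1,3-dioxolan-2-yl]ethyl}cyclohepta-2,4-dien-1-one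
Conditions: chloranil (1.5 equiv), CaCO3, t-BuOH, reflux
Reagents that add atoms: none
Why: quinone dehydrogenation of an enone through its linear dienol (as in the conversion of steroidal 4-en-3-ones to 4,6-dien-3-ones) should introduce the C9=C10 double bond; the other side cannot be dehydrogenated because C1 is quaternary.

**Step 7**
Reactants: 13 (6S)-3,6-dimethyl-6-{2-[2-(propan-2-yl)-1,3-dioxolan-2-yl]ethyl}cyclohepta-2,4-dien-1-one
Product: 15 (6R)-7-chloro-3,6-dimethyl-6-{2-[2-(propan-2-yl)-1,3-dioxolan-2-yl]ethyl}cyclohepta-2,4-dien-1-one, via lithium dienolate 14 (not isolated)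
Conditions: LiN(i-Pr)2, THF, −78 °C; then NCS, −78 to −40 °C; sat. aq. NH4Cl
Reagents that add atoms: N-chlorosuccinimide, ClN1C(=O)CCC1=O
Why: kinetic deprotonation at C5, the only enolisable CH2 of the dienone, and electrophilic chlorination of the enolate; both C5 epimers are usable because C5 is re-enolised in step 9 (the change of descriptor at C1 is only a priority change).

**Step 8**
Reactants: 15 (6R)-7-chloro-3,6-dimethyl-6-{2-[2-(propan-2-yl)-1,3-dioxolan-2-yl]ethyl}cyclohepta-2,4-dien-1-one
Product: 16 (6R)-7-chloro-3,6-dimethyl-6-(4-methyl-3-oxopentyl)cyclohepta-2,4-dien-1-one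
Conditions: PPTS, acetone/H2O (10:1), 50 °C
Reagents that add atoms: water, O
Why: mild acid-catalysed hydrolysis of the dioxolane; the α-chloro ketone and the dienone are stable to pyridinium tosylate.

**Step 9**
Reactants: 16 (6R)-7-chloro-3,6-dimethyl-6-(4-methyl-3-oxopentyl)cyclohepta-2,4-dien-1-one
Product: 18 4α,5α-epoxydauca-7,9-dien-6-one, via chlorohydrin alkoxide 17 (not isolated)
Conditions: KOt-Bu (1.1 equiv), t-BuOH/THF (1:3), −20 to 0 °C
Reagents that add atoms: none
Why: intramolecular Darzens reaction: tert-butoxide deprotonates C5 (α to C6=O and bearing chlorine), the chloro enolate adds reversibly to the isopropyl ketone C4, and the alkoxide then displaces chloride at C5 by intramolecular SN2 attack. The closest known reaction type is the Darzens synthesis of α,β-epoxy ketones from α-halo ketones and ketones, in its intramolecular, ring-forming variant. The cyclopentane closes in a 5-(enolexo)-exo-trig aldol mode and the oxirane in a 3-exo-tet mode. The C1 stereocentre controls both new centres: only the rotamer with C2 perpendicular to the enolate plane and the C15 methyl in that plane can reach C4, which places chlorine syn to the methyl, and only the aldolate with O4 anti to chlorine can close, so the oxirane oxygen should end up on the face opposite to the methyl (4α,5α) while the other aldolates revert by retro-aldol. The step needs enolisation at C5 rather than at the isobutyryl group, secured by the acidifying chlorine, and it needs no Favorskii rearrangement or loss of HCl, secured by the absence of α′ and β hydrogens (C7 is sp2, C1 quaternary). The C5–O bond made here is the temporary bond that fixes the tertiary C4–O configuration.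

**Step 10**
Reactants: 18 4α,5α-epoxydauca-7,9-dien-6-one
Product: 20 4α,5α-epoxy-10α-hydroxydauc-8-en-6-one, via allylboronate 19 (not isolated)
Conditions: B2pin2, CuCl (5 mol%), DPEphos (5 mol%), NaOt-Bu (10 mol%), MeOH (2 equiv), THF, 0 °C to rt; then NaBO3·4H2O, THF/H2O, rt
Reagents that add atoms: sodium perborate, [Na+].[O-]OB=O
Why: copper-catalysed conjugate boration in which the β-methyl group at C8 steers the boryl–copper species to the δ-carbon C10 (1,6-addition) anti to the axial C15 methyl (α-face); α-protonation of the dienolate leaves the C8=C9 double bond, and oxidation of the allylboronate proceeds with retention.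

**Step 11**
Reactants: 20 4α,5α-epoxy-10α-hydroxydauc-8-en-6-one
Product: 22 dauca-5,8-diene-4α,10α-diol, via epoxy hydrazone 21 (not isolated)
Conditions: N2H4·H2O (3 equiv), AcOH (cat.), MeOH, 0 °C to rt
Reagents that add atoms: none
Why: Wharton reaction: the hydrazone of the α,β-epoxy ketone fragments with loss of N2, cleaving the temporary C5–O bond and giving the tertiary allylic alcohol with unchanged C4–O configuration and the C5=C6 double bond.

**Step 12**
Reactants: 22 dauca-5,8-diene-4α,10α-diol; 23 (E)-2-methylbut-2-enoyl chloride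
Product: 24 4α-hydroxydauca-5,8-dien-10α-yl (E)-2-methylbut-2-enoate
Conditions: pyridine, DMAP (cat.), CH2Cl2, 0 °C to rt
Reagents that add atoms: none
Why: DMAP-catalysed acylation of the secondary allylic 10-OH; the tertiary 4-OH should not react, and pyridine avoids deconjugation of the tigloyl group.

**Step 13**
Reactants: 24 4α-hydroxydauca-5,8-dien-10α-yl (E)-2-methylbut-2-enoate
Product: 26 4α,6α-dihydroxy-5αH-dauc-8-en-10α-yl (E)-2-methylbut-2-enoate, via bisboryl adduct 25 (not isolated)
Conditions: 9-BBN (3 equiv), THF, 0 to 65 °C; then NaBO3·4H2O, THF/H2O, rt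
Reagents that add atoms: sodium perborate, [Na+].[O-]OB=O
Why: hydroboration–oxidation places boron on the less substituted C6 and hydrogen on C5 in a syn addition from the α-face (the β-face carries the C15 methyl and the isopropyl group), which should set 5α-H (trans ring fusion) and 6α-OH together; a dialkylborane with one B–H cannot bridge the 1,4-diene, and the C8=C9 bond next to the ester-bearing neopentyl C10 and the electron-poor tiglate double bond should react more slowly.

**Step 14**
Reactants: 26 4α,6α-dihydroxy-5αH-dauc-8-en-10α-yl (E)-2-methylbut-2-enoate; 27 4-(acetyloxy)benzoyl chloride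
Product: 28 6α-[4-(acetyloxy)benzoyloxy]-4α-hydroxy-5αH-dauc-8-en-10α-yl (E)-2-methylbut-2-enoate
Conditions: pyridine, DMAP (cat.), CH2Cl2, rt
Reagents that add atoms: none
Why: acylation of the only secondary alcohol; the tertiary 4-OH is inert under these conditions.

**Step 15**
Reactants: 28 6α-[4-(acetyloxy)benzoyloxy]-4α-hydroxy-5αH-dauc-8-en-10α-yl (E)-2-methylbut-2-enoate
Product: 29 (3S,3aS,4S,8R,8aS)-3-hydroxy-6,8a-dimethyl-8-{[(2E)-2-methylbut-2-enoyl]oxy}-3-(propan-2-yl)-1,2,3,3a,4,5,8,8a-octahydroazulen-4-yl 4-hydroxybenzoate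
Conditions: NH4OAc, MeOH/H2O (4:1), rt
Reagents that add atoms: none
Why: chemoselective methanolysis of the aryl acetate (phenoxide is a far better leaving group than an alkoxide) should free the phenol and leave the benzoate and tiglate esters intact.

**Compound list**

1 | 2,5-dimethylfuran | Cc1ccc(C)o1 | starting material
2 | 1,1,3,3-tetrabromopropan-2-one | BrC(Br)C(=O)C(Br)Br | starting material
3 | 2,4-dibromo-1,5-dimethyl-8-oxabicyclo[3.2.1]oct-6-en-3-one (bromine epimers) | C[C@]12C=C[C@](C)(O1)C(Br)C(=O)C2Br | intermediate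
4 | 1,5-dimethyl-8-oxabicyclo[3.2.1]oct-6-en-3-one (meso) | C[C@]12C=C[C@](C)(O1)CC(=O)C2 | intermediate
5 | 1,5-dimethyl-8-oxabicyclo[3.2.1]octan-3-one (meso) | C[C@]12CC[C@](C)(O1)CC(=O)C2 | intermediate
6 | 3,6-dimethyl-6-(trimethylsilyloxy)cyclohept-2-en-1-one (racemic) | CC1=CC(=O)CC(C)(O[Si](C)(C)C)CC1 | intermediate
7 | 3,6-dimethylcyclohepta-2,6-dien-1-one | CC1=CC(=O)C=C(C)CC1 | intermediate
8 | 4-methylpent-1-en-3-one | CC(C)C(=O)C=C | starting material
9 | 1-bromo-4-methylpentan-3-one | CC(C)C(=O)CCBr | intermediate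
10 | 2-(2-bromoethyl)-2-(propan-2-yl)-1,3-dioxolane | CC(C)C1(CCBr)OCCO1 | intermediate
11 | {2-[2-(propan-2-yl)-1,3-dioxolan-2-yl]ethyl}magnesium bromide | CC(C)C1(CC[Mg]Br)OCCO1 | intermediate
12 | (6S)-3,6-dimethyl-6-{2-[2-(propan-2-yl)-1,3-dioxolan-2-yl]ethyl}cyclohept-2-en-1-one | O=C1C=C(C)CC[C@@](C)(CCC2(C(C)C)OCCO2)C1 | intermediate
13 | (6S)-3,6-dimethyl-6-{2-[2-(propan-2-yl)-1,3-dioxolan-2-yl]ethyl}cyclohepta-2,4-dien-1-one | O=C1C=C(C)C=C[C@@](C)(CCC2(C(C)C)OCCO2)C1 | intermediate
14 | lithium dienolate of 13 (enolate double bond C5=C6) | [Li]OC1=C[C@](C)(CCC2(C(C)C)OCCO2)C=CC(C)=C1 | intermediate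
15 | (6R)-7-chloro-3,6-dimethyl-6-{2-[2-(propan-2-yl)-1,3-dioxolan-2-yl]ethyl}cyclohepta-2,4-dien-1-one (both C7 epimers) | O=C1C=C(C)C=C[C@@](C)(CCC2(C(C)C)OCCO2)C1Cl | intermediate
16 | (6R)-7-chloro-3,6-dimethyl-6-(4-methyl-3-oxopentyl)cyclohepta-2,4-dien-1-one (both C7 epimers) | O=C1C=C(C)C=C[C@@](C)(CCC(=O)C(C)C)C1Cl | intermediate
17 | potassium 5β-chloro-6-oxodauca-7,9-dien-4α-olate | O=C1C=C(C)C=C[C@@]2(C)CC[C@]([O-])(C(C)C)[C@@]12Cl.[K+] | intermediate
18 | 4α,5α-epoxydauca-7,9-dien-6-one | O=C1C=C(C)C=C[C@@]2(C)CC[C@@]3(C(C)C)O[C@@]123 | intermediate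
19 | 4α,5α-epoxy-10α-(4,4,5,5-tetramethyl-1,3,2-dioxaborolan-2-yl)dauc-8-en-6-one | O=C1CC(C)=C[C@@H](B2OC(C)(C)C(C)(C)O2)[C@@]3(C)CC[C@@]4(C(C)C)O[C@@]134 | intermediate
20 | 4α,5α-epoxy-10α-hydroxydauc-8-en-6-one | O=C1CC(C)=C[C@@H](O)[C@@]2(C)CC[C@@]3(C(C)C)O[C@@]123 | intermediate
21 | hydrazone of 20 | NN=C1CC(C)=C[C@@H](O)[C@@]2(C)CC[C@@]3(C(C)C)O[C@@]123 | intermediate
22 | dauca-5,8-diene-4α,10α-diol | O[C@@H]1C=C(C)CC=C2[C@]1(C)CC[C@]2(O)C(C)C | intermediate
23 | (E)-2-methylbut-2-enoyl chloride (tigloyl chloride) | C/C=C(\C)C(Cl)=O | starting material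
24 | 4α-hydroxydauca-5,8-dien-10α-yl (E)-2-methylbut-2-enoate | C/C=C(\C)C(=O)O[C@@H]1C=C(C)CC=C2[C@]1(C)CC[C@]2(O)C(C)C | intermediate
25 | 6α-(9-borabicyclo[3.3.1]nonan-9-yl)-4α-(9-borabicyclo[3.3.1]nonan-9-yloxy)-5αH-dauc-8-en-10α-yl (E)-2-methylbut-2-enoate | C/C=C(\C)C(=O)O[C@@H]1C=C(C)C[C@H](B3C4CCCC3CCC4)[C@@H]2[C@]1(C)CC[C@]2(OB5C6CCCC5CCC6)C(C)C | intermediate
26 | 4α,6α-dihydroxy-5αH-dauc-8-en-10α-yl (E)-2-methylbut-2-enoate | C/C=C(\C)C(=O)O[C@@H]1C=C(C)C[C@H](O)[C@@H]2[C@]1(C)CC[C@]2(O)C(C)C | intermediate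
27 | 4-(acetyloxy)benzoyl chloride | CC(=O)Oc1ccc(cc1)C(Cl)=O | starting material
28 | 6α-[4-(acetyloxy)benzoyloxy]-4α-hydroxy-5αH-dauc-8-en-10α-yl (E)-2-methylbut-2-enoate | C/C=C(\C)C(=O)O[C@@H]1C=C(C)C[C@H](OC(=O)c2ccc(OC(C)=O)cc2)[C@@H]2[C@]1(C)CC[C@]2(O)C(C)C | intermediate
29 | (3S,3aS,4S,8R,8aS)-3-hydroxy-6,8a-dimethyl-8-{[(2E)-2-methylbut-2-enoyl]oxy}-3-(propan-2-yl)-1,2,3,3a,4,5,8,8a-octahydroazulen-4-yl 4-hydroxybenzoate | C/C=C(\C)C(=O)O[C@@H]1C=C(C)C[C@H](OC(=O)c2ccc(O)cc2)[C@@H]2[C@]1(C)CC[C@]2(O)C(C)C | target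

**Step count and risks**

Total step count: 15. Longest linear sequence: 14 steps (steps 1–3 and 5–15, from 2,5-dimethylfuran); step 4 is a one-step side branch.

Steps most likely to fail:

Step 9. The chloro enolate may revert by retro-aldol faster than the oxirane closes on the hindered tertiary centre, or the isobutyryl enolate may attack the activated chloro ketone carbonyl instead. The fallback separates ring closure from oxygenation and sets out from 13. Ketal hydrolysis (PPTS, aqueous acetone) should give (6S)-3,6-dimethyl-6-(4-methyl-3-oxopentyl)cyclohepta-2,4-dien-1-one F1. Intramolecular aldol condensation (KOH, EtOH, rt) should close the cyclopentene to dauca-4,7,9-trien-6-one F2. Conjugate boration under the conditions of step 10 should give 10α-(4,4,5,5-tetramethyl-1,3,2-dioxaborolan-2-yl)dauca-4,8-dien-6-one F3, oxidised without isolation to 10α-hydroxydauca-4,8-dien-6-one F4. Weitz–Scheffer epoxidation of the tetrasubstituted enone from the α-face under aprotic conditions (t-BuOOLi from t-BuOOH and n-BuLi, THF, −20 °C) should then give 20, where the route is rejoined.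

Step 10. Conjugate boration may lose regioselectivity (1,4 against 1,6), may attack C10 from the wrong face, or base may move the C8=C9 double bond into conjugation. The fallback sets out from 18 and uses electrophilic oxygenation. Peracid epoxidation of the distal double bond (mCPBA, NaHCO3, CH2Cl2, 0 °C; α-face, as for steroidal 4,6-dien-3-ones) should give 4α,5α:9α,10α-diepoxydauc-7-en-6-one F5. Hydrogenolysis of the alkenyl oxirane (Pd2(dba)3·CHCl3, PBu3, HCO2H, Et3N, dioxane) should deliver hydride to the allylic carbon C9 and give 4α,5α-epoxy-10α-hydroxydauc-7-en-6-one F6. Deconjugation (LiN(i-Pr)2, 2.2 equiv, THF, −78 °C, γ-deprotonation at C9, then kinetic α-protonation with AcOH) should return 20.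

Step 13. Hydroboration may lose chemoselectivity among the three C=C bonds (including conjugate reduction of the tiglate) or may attack C5=C6 from the β-face.

**Further compounds**

F1 | step 9 | (6S)-3,6-dimethyl-6-(4-methyl-3-oxopentyl)cyclohepta-2,4-dien-1-one | O=C1C=C(C)C=C[C@@](C)(CCC(=O)C(C)C)C1
F2 | step 9 | dauca-4,7,9-trien-6-one | O=C1C=C(C)C=C[C@@]2(C)CCC(C(C)C)=C12
F3 | step 9 | 10α-(4,4,5,5-tetramethyl-1,3,2-dioxaborolan-2-yl)dauca-4,8-dien-6-one | O=C1CC(C)=C[C@@H](B2OC(C)(C)C(C)(C)O2)[C@@]3(C)CCC(C(C)C)=C13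
F4 | step 9 | 10α-hydroxydauca-4,8-dien-6-one | O=C1CC(C)=C[C@@H](O)[C@@]2(C)CCC(C(C)C)=C12
F5 | step 10 | 4α,5α:9α,10α-diepoxydauc-7-en-6-one | O=C1C=C(C)[C@H]3O[C@H]3[C@@]2(C)CC[C@@]4(C(C)C)O[C@@]124
F6 | step 10 | 4α,5α-epoxy-10α-hydroxydauc-7-en-6-one | O=C1C=C(C)C[C@@H](O)[C@@]2(C)CC[C@@]3(C(C)C)O[C@@]123
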